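**Plan**

- Retrosynthesis: the last cut is the aryl–acyl bond C4–C4a of the pyranone (chromone numbering O1, C2, C3, C4, C4a, C5–C8, C8a). This opens the target to a (Z)-3-aryloxy-2-(4-methoxybenzyl)acrylic acid. Further cuts are the enol ether bond O1–C2 (phenol + enol tosylate), C2–C3 (ester + formate) and the C8–CHO bond.
- Enabling feature: ring A is hexasubstituted. With CHO on C8, OH on C7, CH3 on C6, OCH3 on C5 and O1 on C8a, C4a is its only C–H. It lies ortho to O1 and to the C5 methoxyl and para to the C7 hydroxyl, so an acyl cation tethered through O1–C2=C3 can close nowhere else.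
- Forward: ring A comes from symmetric 3,5-dimethoxy-4-methylphenol, which allows one ortho-formylation product and has one hydroxyl to vinylate. The side chain is joined as an enol tosylate, the methyl ether chelated to the aldehyde is removed to free the C7 hydroxyl, the ester is saponified, and the pyranone (the only ring made) closes last.
- Stereochemistry: the target has no stereocentre and no stereogenic double bond. Only the enol ether geometry of the intermediates matters; it is set Z by chelation-controlled enol tosylation and carried on by retentive vinylic substitution.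

Key step: step 8

Assumption: the enol ethers 8–13 are drawn Z (tosyloxy or aryloxy cis to the carboxyl group); any E isomer carried along is expected to converge in step 8, where the acyl-activated push–pull alkene can rotate about C2–C3.

**Route**

Step 1
Reactants: 1 2,6-dimethoxytoluene
Product: 3 3,5-dimethoxy-4-methylphenol, via pinacol arylboronate 2 (not isolated)
Conditions: [Ir(OMe)(cod)]2 (1.5 mol %), dtbpy (3 mol %), B2pin2 (0.6 equiv), THF, 80 °C; then aq. NaOH, 30 % H2O2, 0 °C → rt; dil. HCl
Reagents that add atoms: hydrogen peroxide, OO (the phenol oxygen of 3); bis(pinacolato)diboron, CC1(C)OB(OC1(C)C)B1OC(C)(C)C(C)(C)O1 (the Bpin group of intermediate 2 only)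
Why: Sterically governed Ir-catalysed C–H borylation (Hartwig–Miyaura type) should take the only C–H of 1 without an ortho substituent, the one para to the methyl group, and the boronate is then oxidised in the same flask at the same carbon (borylation–oxidation phenol synthesis).

Step 2
Reactants: 3 3,5-dimethoxy-4-methylphenol
Product: 4 2-hydroxy-4,6-dimethoxy-5-methylbenzaldehyde
Conditions: MgCl2, Et3N, (CH2O)n, MeCN, reflux; then 1 M HCl
Reagents that add atoms: paraformaldehyde (as formaldehyde), C=O
Why: Magnesium-phenoxide-directed ortho-formylation (Casnati–Skattebøl) puts the formyl group only ortho to the hydroxyl; the two ortho positions of 3 are equivalent by symmetry and the para position carries the methyl group, so a single aldehyde can form.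

Step 3
Reactants: 5 methyl 3-(4-methoxyphenyl)propanoate; 6 methyl formate
Product: 7 methyl 2-formyl-3-(4-methoxyphenyl)propanoate
Conditions: NaH, THF, cat. MeOH, 0 °C → rt; then cold 1 M HCl
Reagents that add atoms: none
Why: Crossed Claisen condensation: the ester enolate of 5 is C-formylated by non-enolisable 6, the equilibrium is pulled forward by deprotonation of the β-formyl ester, and the methyl/methyl pairing excludes ester scrambling by alkoxide exchange.

Step 4
Reactants: 7 methyl 2-formyl-3-(4-methoxyphenyl)propanoate
Product: 8 methyl (Z)-2-(4-methoxybenzyl)-3-(tosyloxy)acrylate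
Conditions: TsCl, N-methylimidazole, LiOH, CH2Cl2, 0 °C
Reagents that add atoms: p-toluenesulfonyl chloride, Cc1ccc(cc1)S(Cl)(=O)=O
Why: Stereoselective enol sulfonylation: the lithium enolate of 7 is held as a chelate between the enolate and ester oxygens, which fixes the O–C=C–C=O unit in the Z arrangement, and the N-sulfonylimidazolium formed from TsCl and N-methylimidazole tosylates that oxygen.

Step 5
Reactants: 4 2-hydroxy-4,6-dimethoxy-5-methylbenzaldehyde; 8 methyl (Z)-2-(4-methoxybenzyl)-3-(tosyloxy)acrylate
Product: 9 methyl (Z)-3-(2-formyl-3,5-dimethoxy-4-methylphenoxy)-2-(4-methoxybenzyl)acrylate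
Conditions: Cs2CO3, DMF, 25 → 50 °C
Reagents that add atoms: none
Why: Vinylic nucleophilic substitution by addition–elimination (SNV): the caesium phenoxide of 4, the only hydroxyl present, adds to the β-carbon of the acrylate and the resulting ester enolate expels tosylate before it can rotate, so the oxygen that becomes O1 is fixed and the Z geometry should be retained.

Step 6
Reactants: 9 methyl (Z)-3-(2-formyl-3,5-dimethoxy-4-methylphenoxy)-2-(4-methoxybenzyl)acrylate
Product: 11 methyl (Z)-3-(2-formyl-3-hydroxy-5-methoxy-4-methylphenoxy)-2-(4-methoxybenzyl)acrylate, via aryloxydichloroborane 10 (not isolated)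
Conditions: BCl3 (2 equiv), CH2Cl2, −78 → 0 °C; then H2O
Reagents that add atoms: boron trichloride, ClB(Cl)Cl (the BCl2 group of intermediate 10 only; nothing but hydrogen is added to 11)
Why: Chelation-controlled aryl methyl ether cleavage: BCl3 bound to the aldehyde oxygen forms a six-membered chelate with the adjacent methoxyl (the future C7 oxygen) and chloride removes its methyl group, while the non-chelated future C5 methoxyl, the anisyl methoxyl, the methyl ester and the sp2 C–O bond of the enol ether should survive at low temperature.

Step 7
Reactants: 11 methyl (Z)-3-(2-formyl-3-hydroxy-5-methoxy-4-methylphenoxy)-2-(4-methoxybenzyl)acrylate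
Product: 12 (Z)-3-(2-formyl-3-hydroxy-5-methoxy-4-methylphenoxy)-2-(4-methoxybenzyl)acrylic acid
Conditions: LiOH·H2O, THF/H2O, 0 °C → rt; then 1 M HCl to pH 3, 0 °C
Reagents that add atoms: lithium hydroxide, [Li+].[OH-] (the carboxyl oxygen)
Why: Ester saponification (BAc2) in a methanol-free medium; the salicylaldehyde-type phenol is deprotonated first, which makes the aryloxide a poor leaving group for hydroxide addition–elimination at the β-carbon and shields the aldehyde.

Step 8
Reactants: 12 (Z)-3-(2-formyl-3-hydroxy-5-methoxy-4-methylphenoxy)-2-(4-methoxybenzyl)acrylic acid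
Product: 14 7-hydroxy-5-methoxy-3-(4-methoxybenzyl)-6-methyl-4-oxo-4H-chromene-8-carbaldehyde (the target), via mixed trifluoroacetic anhydride 13 (not isolated)
Conditions: TFAA (1.5 equiv), CH2Cl2, 0 °C; then TfOH (0.5 equiv), 0 °C → rt; aq. NaHCO3
Reagents that add atoms: trifluoroacetic anhydride, O=C(OC(=O)C(F)(F)F)C(F)(F)F (the trifluoroacetyl group of intermediate 13 only; none of its atoms remain in 14)
Why: TFAA turns the acid into mixed anhydride 13, which under triflic acid ionises towards an acylium ion stabilised by the enol ether oxygen and attacks C4a in an intramolecular Friedel–Crafts acylation, loss of the C4a proton giving the chromone; this is the known acid-mediated cyclisation of 3-aryloxyacrylic acids to chromones. The pyranone closes as a six-membered ring by attack of the arene carbon on the acyl carbon, whose C=O stays outside the new ring (6-exo-trig at the anhydride carbonyl). No stereocentre is formed; the step needs only the Z enol ether, and because the acyl-activated push–pull acrylate has little C2–C3 double-bond character any E isomer should rotate into the reactive geometry. Site selectivity comes from the substitution pattern: C4a is the only hydrogen-bearing carbon of ring A and is activated by O1 and the C5 methoxyl (ortho) and the C7 hydroxyl (para), while the C8 formyl group is meta to it and occupies the second position ortho to O1. Closure onto the anisyl ring would give a five-membered indanone at a carbon meta to its methoxyl and should be much slower. Forming 13 before the strong acid is added keeps the acrylate alkene electron-poor, which should suppress Prins-type addition of C3 to the protonated aldehyde, and substoichiometric TfOH limits O-protonation of the formyl group, which would drain ring A of electron density.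

**Compound list**

1 | 2,6-dimethoxytoluene | COc1cccc(OC)c1C | starting material
2 | 2-(3,5-dimethoxy-4-methylphenyl)-4,4,5,5-tetramethyl-1,3,2-dioxaborolane | COc1cc(B2OC(C)(C)C(C)(C)O2)cc(OC)c1C | intermediate (not isolated)
3 | 3,5-dimethoxy-4-methylphenol | COc1cc(O)cc(OC)c1C | intermediate
4 | 2-hydroxy-4,6-dimethoxy-5-methylbenzaldehyde | COc1cc(O)c(C=O)c(OC)c1C | intermediate
5 | methyl 3-(4-methoxyphenyl)propanoate | COC(=O)CCc1ccc(OC)cc1 | starting material
6 | methyl formate | COC=O | starting material
7 | methyl 2-formyl-3-(4-methoxyphenyl)propanoate (racemic, enolisable; drawn as the aldehyde tautomer) | COC(=O)C(C=O)Cc1ccc(OC)cc1 | intermediate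
8 | methyl (Z)-2-(4-methoxybenzyl)-3-(tosyloxy)acrylate | COC(=O)/C(Cc1ccc(OC)cc1)=C\OS(=O)(=O)c1ccc(C)cc1 | intermediate
9 | methyl (Z)-3-(2-formyl-3,5-dimethoxy-4-methylphenoxy)-2-(4-methoxybenzyl)acrylate | COC(=O)/C(Cc1ccc(OC)cc1)=C\Oc1cc(OC)c(C)c(OC)c1C=O | intermediate
10 | methyl (Z)-3-[3-(dichloroboranyloxy)-2-formyl-5-methoxy-4-methylphenoxy]-2-(4-methoxybenzyl)acrylate | COC(=O)/C(Cc1ccc(OC)cc1)=C\Oc1cc(OC)c(C)c(OB(Cl)Cl)c1C=O | intermediate (not isolated)
11 | methyl (Z)-3-(2-formyl-3-hydroxy-5-methoxy-4-methylphenoxy)-2-(4-methoxybenzyl)acrylate | COC(=O)/C(Cc1ccc(OC)cc1)=C\Oc1cc(OC)c(C)c(O)c1C=O | intermediate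
12 | (Z)-3-(2-formyl-3-hydroxy-5-methoxy-4-methylphenoxy)-2-(4-methoxybenzyl)acrylic acid | COc1ccc(C/C(C(=O)O)=C/Oc2cc(OC)c(C)c(O)c2C=O)cc1 | intermediate (key-step precursor)
13 | (Z)-3-(2-formyl-3-hydroxy-5-methoxy-4-methylphenoxy)-2-(4-methoxybenzyl)acrylic trifluoroacetic anhydride | COc1ccc(C/C(C(=O)OC(=O)C(F)(F)F)=C/Oc2cc(OC)c(C)c(O)c2C=O)cc1 | intermediate (not isolated)
14 | 7-hydroxy-5-methoxy-3-(4-methoxybenzyl)-6-methyl-4-oxo-4H-chromene-8-carbaldehyde | COc1ccc(Cc2coc3c(C=O)c(O)c(C)c(OC)c3c2=O)cc1 | target

**Step count**

Total steps: 8. Longest linear sequence: 6 steps (1 → 2 → 5 → 6 → 7 → 8; the ester branch 3 → 4 → 5 → 6 → 7 → 8 is equally long).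

**Steps most likely to fail**

Step 8. The closure may stall because O-protonation of the C8 aldehyde pulls the oxygen lone pairs of ring A away from C4a. The protonated aldehyde may also be attacked by C3 of the enol ether, followed by loss of CO2. Transient O-trifluoroacetylation of the C7 hydroxyl would lower the activation further. The fallback sets out from 12 and masks the aldehyde before the acid step. Ethane-1,2-dithiol with BF3·OEt2 in CH2Cl2 at 0 °C should give (Z)-3-[2-(1,3-dithiolan-2-yl)-3-hydroxy-5-methoxy-4-methylphenoxy]-2-(4-methoxybenzyl)acrylic acid F1. With the carbonyl acceptor gone, Eaton's reagent at 25–40 °C should close the ring at C4a to 8-(1,3-dithiolan-2-yl)-7-hydroxy-5-methoxy-3-(4-methoxybenzyl)-6-methyl-4H-chromen-4-one F2. Alkylative hydrolysis of the dithiolane (MeI, CaCO3, aqueous MeCN) then returns to the route at 14.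

Step 5. The phenoxide of 4 is chelated to the aldehyde and flanked on one side, so it may add only slowly to the trisubstituted acceptor. It may also attack sulfur instead of carbon, transferring the sulfonyl group and returning 7.

Step 6. The Lewis acid may activate the acrylate so that chloride cleaves the aryl vinyl ether by addition–elimination, or a second methyl ether may be lost on warming. The fallback sets out from 4 and performs the chelation-controlled demethylation before the enol ether exists. BCl3 in CH2Cl2 (or AlCl3 in MeCN) should give 2,6-dihydroxy-4-methoxy-3-methylbenzaldehyde F3. Its two chelated hydroxyls differ sterically; with one equivalent of Cs2CO3 in DMF the hydroxyl flanked by hydrogen, not the one buttressed by the methyl group, is expected to add to tosylate 8. This returns to the route at 11, with any regioisomer or bis-ether removed by chromatography.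

Further compounds
F1 | step 8 | (Z)-3-[2-(1,3-dithiolan-2-yl)-3-hydroxy-5-methoxy-4-methylphenoxy]-2-(4-methoxybenzyl)acrylic acid | COc1ccc(C/C(C(=O)O)=C/Oc2cc(OC)c(C)c(O)c2C3SCCS3)cc1
F2 | step 8 | 8-(1,3-dithiolan-2-yl)-7-hydroxy-5-methoxy-3-(4-methoxybenzyl)-6-methyl-4H-chromen-4-one | COc1ccc(Cc2coc3c(C4SCCS4)c(O)c(C)c(OC)c3c2=O)cc1
F3 | step 6 | 2,6-dihydroxy-4-methoxy-3-methylbenzaldehyde | COc1cc(O)c(C=O)c(O)c1C
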